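## Analysis of the target

The target (22) is an open-chain C22 furanoterpenoid acid. Its C15 chain (C1 = CO2H) ends in a furan-3-yl ring at C15 and carries methyl groups at C4, C8 and C12. It has a (4Z)-trisubstituted alkene (C4=C5; C3 and C6 cis) and a (9E,11E)-diene (C9=C10–C11=C12, methyl on C12). There are two stereocentres: C2 (R, secondary alcohol α to the acid) and C8 (S, methyl-bearing, allylic to the diene). They are 1,7-related across the C4=C5 alkene, so neither can direct the other, and C2 epimers will not be separable in practice; each centre must be set independently with high fidelity. The feature that decides the strategy is the array C2(OH)–C3H2–C4(CH3)=C5H: a homoallylic alcohol whose trisubstituted alkene is Z, one methylene away from the carbinol carbon. Sensitive groups are the 3-alkylfuran (acid, electrophiles, oxidants), the diene with its tertiary allylic C8–H (acid, organolithiums, oxidants, metathesis catalysts), and the β,γ-unsaturated α-hydroxy acid. The difficulty is control rather than size: a Z-trisubstituted alkene, two remote stereocentres, and an endgame that tolerates furan and diene.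

## Retrosynthetic reasoning

**22 ⇒ 21.** The acid is released last from its ethyl ester 21 by mild saponification, so no protecting group is needed on the C2 hydroxyl.

**21 ⇒ 20 + 18 (cut C2–C3).** The C2–C5 array is the retron of an allylboration. Aldehyde 18 supplies C1–C2, and the α-substituted 2-methylallylboronate 20 supplies C3–C5 with the whole C6–C15 chain on its boron-bearing carbon. The forward reaction must make C2–C3, move the alkene to C4=C5 with Z geometry, and translate the C5–B configuration into the C2–O configuration. Cutting here removes the Z-alkene and the C2 centre in one operation and leaves a precursor whose only new stereocentre is a C–B carbon.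

**20 ⇒ 16 + 17 via 19 (cut C4–C5).** 20 is not isolated. It arises in the same flask from the α-carbamoyloxy boronate 16 and Grignard reagent 17 through boronate complex 19 and a stereospecific 1,2-shift. Boron is placed on C5 first and the nucleophile is 17, so that no α-oxygenated organolithium ever meets the diene (it would cyclise onto C9) and no alkyllithium meets diene or furan.

**16 ⇒ 8 + 15 (cut C10–C11).** The (9E,11E)-diene is made by a stereoretentive sp2–sp2 coupling of the (E)-alkenylboronate in 8 with the (E)-iodoalkene 15. The diene must be in place before the key step: once C4=C5 exists, metathesis at C9 would ring-close onto it (C5–C9 cyclopentene). The secondary α-oxygenated boronate at C5 is a spectator in this coupling.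

**8 ⇒ 6 + 7; 6 ⇒ 4 (via 5) ⇒ 3 ⇒ 1 (via 2).** The alkenylboronate comes from cross-metathesis of the terminal vinyl group of 6 with 7; at this stage the molecule has no second alkene. The C5–B centre of 6 is set by enantioselective deprotonation–borylation of carbamate 4 through lithiated carbamate 5. 4 comes from alcohol 3, and 3 from chemoselective cleavage of the trisubstituted alkene of 1, which delivers C5–C10 with the C8 stereocentre intact.

**15 ⇒ 13 (via 14) ⇒ 12 ⇒ 9 + 10 (via 11).** The (E)-trisubstituted iodoalkene is the product of a syn-carboalumination/iodination of terminal alkyne 13. 13 is reached by desilylation of 12, made by sp3–sp2 coupling of the zinc reagent 11 (from 10) with 9.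

## Alternatives that were turned down

**Alternative 1:** (textbook) Cut C2–C3 as an enolate alkylation. The (Z)-allylic bromide A1 (from a Still–Gennari olefination, ester reduction and bromination) would alkylate the enolate of the chiral N-glycolyl oxazolidinone A2 (the enantiomer that gives 2R in the target), followed by auxiliary removal and O-deprotection. It was turned down for three reasons:
- Each stereo-element is bought separately with its own reagent, about six operations for C1–C5 against one.
- A1 is a Z-allylic halide that can isomerise (ionisation, SN2′) and carries diene and furan through reduction and halogenation.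
- The ether protecting group on C2 would have to be removed oxidatively or by hydrogenolysis beside a furan and a diene.

**Alternative 2:** Cut C2–C3 as a [2,3]-Wittig rearrangement. Allylic alcohol A3 (from the isopropylidene end of 1 by asymmetric epoxidation and epoxide-to-allylic-alcohol isomerisation) would be etherified to glycolate A4, and its ester enolate rearranged with transfer of chirality from C5–O to C2. It was turned down on mechanistic grounds:
- The migrating terminus C3 is an unsubstituted CH2, so the C2 configuration depends only on the exo/endo orientation of the enolate in the five-membered transition state.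
- Endo places the chelated enolate over the C4 methyl; exo places it beside a pseudo-axial chain; a pseudo-equatorial chain eclipses the C4 methyl.
- The Z preference of 2-methylallyl ethers is secure only for non-stabilised carbanions.
- Z/E and C2 mixtures are therefore to be expected, and the C2 epimers are inseparable.
- The [3,3] counterpart from A3 would give the 4E alkene.

**Alternative 3:** Cut C7–C8 by a nickel-catalysed enantioconvergent Negishi coupling of the racemic dienyl chloride A5 with alkylzinc A6, setting C8 from a racemate while joining the halves. It was turned down because: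
- The pentadienyl–nickel intermediate has three termini (C8, C10, C12), and regiocontrol on such a system is unsecured.
- A6 still contains the whole C2/Z-alkene problem, so a second demanding step would remain.
- C8 comes free of charge from 1 in the chosen route.

Key step: step 9

Remark (assumption): 1 is the (S)-enantiomer of commercial β-citronellene in high enantiomeric purity, and (−)-sparteine is the chiral diamine; C8 of the target is carried unchanged from 1.

## Route

Step 1
Reactants: 1 (3S)-3,7-dimethylocta-1,6-diene
Product: 3 (4S)-4-methylhex-5-en-1-ol, via aldehyde 2 (not isolated)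
Conditions: O3 (1 equiv, Sudan III end point), CH2Cl2/MeOH, −78 °C; then NaBH4, −78 → 0 °C
Reagents that add atoms: ozone, [O-][O+]=O
Why: Chemoselective ozonolysis with reductive work-up; the electron-rich trisubstituted alkene reacts far faster than the monosubstituted vinyl group, and C8 (here C4) is not touched.

Step 2
Reactants: 3 (4S)-4-methylhex-5-en-1-ol
Product: 4 (4S)-4-methylhex-5-en-1-yl N,N-diisopropylcarbamate
Conditions: i-Pr2NCOCl, Et3N, CH2Cl2, reflux
Reagents that add atoms: N,N-diisopropylcarbamoyl chloride, CC(C)N(C(C)C)C(Cl)=O
Why: O-Carbamoylation; the hindered carbamate is the directing group for the next step and the leaving group of the key step.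

Step 3
Reactants: 4 (4S)-4-methylhex-5-en-1-yl N,N-diisopropylcarbamate
Product: 6 (1S,4S)-4-methyl-1-(4,4,5,5-tetramethyl-1,3,2-dioxaborolan-2-yl)hex-5-en-1-yl N,N-diisopropylcarbamate, via lithiated carbamate 5 (not isolated)
Conditions: s-BuLi, (−)-sparteine, Et2O, −78 °C, 5 h; i-PrOBpin, −78 °C; AcOH, −78 °C → rt
Reagents that add atoms: 2-isopropoxy-4,4,5,5-tetramethyl-1,3,2-dioxaborolane, CC(C)OB1OC(C)(C)C(C)(C)O1
Why: Hoppe deprotonation: s-BuLi/(−)-sparteine removes the pro-S hydrogen next to the carbamate oxygen (reagent control), and the configurationally stable 5 is borylated with retention to set the C–B centre as S; the isolated terminal alkene does not undergo carbolithiation at −78 °C, and the cold protic quench releases isopropoxide before any 1,2-shift can occur.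

Step 4
Reactants: 6 (1S,4S)-4-methyl-1-(4,4,5,5-tetramethyl-1,3,2-dioxaborolan-2-yl)hex-5-en-1-yl N,N-diisopropylcarbamate; 7 4,4,5,5-tetramethyl-2-vinyl-1,3,2-dioxaborolane
Product: 8 (1S,4S,5E)-4-methyl-1,6-bis(4,4,5,5-tetramethyl-1,3,2-dioxaborolan-2-yl)hex-5-en-1-yl N,N-diisopropylcarbamate
Conditions: 7 (3 equiv), Hoveyda–Grubbs II (5 mol%), CH2Cl2, 40 °C
Reagents that add atoms: none
Why: Olefin cross-metathesis of a terminal alkene with a vinylboronate should give the (E)-alkenylboronate; 6 has no second alkene, so no ring closure can compete, and the sp3 C–B bond and carbamate are inert to the ruthenium carbene.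

Step 5
Reactants: 9 3-bromofuran; 10 (5-iodopent-1-yn-1-yl)trimethylsilane
Product: 12 [5-(furan-3-yl)pent-1-yn-1-yl]trimethylsilane, via alkylzinc iodide 11 (not isolated)
Conditions: Zn, LiCl, THF, 40 °C (10 → 11); then 9, Pd(OAc)2/SPhos (2 mol%), THF, rt
Reagents that add atoms: none
Why: Zinc insertion into the primary iodide followed by Negishi sp3–sp2 coupling with the heteroaryl bromide; the silyl group keeps the alkyne out of the palladium chemistry.

Step 6
Reactants: 12 [5-(furan-3-yl)pent-1-yn-1-yl]trimethylsilane
Product: 13 3-(pent-4-yn-1-yl)furan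
Conditions: K2CO3 (cat.), MeOH, rt
Reagents that add atoms: none
Why: Base-catalysed protodesilylation of the alkynylsilane; the furan is untouched.

Step 7
Reactants: 13 3-(pent-4-yn-1-yl)furan
Product: 15 3-[(4E)-5-iodo-4-methylpent-4-en-1-yl]furan, via alkenylalane 14 (not isolated)
Conditions: Me3Al, Cp2ZrCl2 (cat.), CH2Cl2, 0 °C → rt; then I2, THF, −30 → 0 °C
Reagents that add atoms: trimethylaluminium, C[Al](C)C; iodine, II
Why: Negishi zirconium-catalysed carboalumination adds methyl and aluminium syn across the terminal alkyne (methyl to the internal carbon), and iodinolysis with retention gives the (E)-2-methyl-1-iodoalkene that becomes C11=C12.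

Step 8
Reactants: 8 (1S,4S,5E)-4-methyl-1,6-bis(4,4,5,5-tetramethyl-1,3,2-dioxaborolan-2-yl)hex-5-en-1-yl N,N-diisopropylcarbamate; 15 3-[(4E)-5-iodo-4-methylpent-4-en-1-yl]furan
Product: 16 (1S,4S,5E,7E)-11-(furan-3-yl)-4,8-dimethyl-1-(4,4,5,5-tetramethyl-1,3,2-dioxaborolan-2-yl)undeca-5,7-dien-1-yl N,N-diisopropylcarbamate
Conditions: Pd(dppf)Cl2 (5 mol%), K3PO4 (aq), THF, rt
Reagents that add atoms: none
Why: Suzuki–Miyaura alkenyl–alkenyl coupling with retention at both alkenes should give the (E,E)-diene; only the sp2 boronate transmetalates under these conditions, and the secondary α-oxygenated alkylboronate stays intact.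

Step 9
Reactants: 16 (1S,4S,5E,7E)-11-(furan-3-yl)-4,8-dimethyl-1-(4,4,5,5-tetramethyl-1,3,2-dioxaborolan-2-yl)undeca-5,7-dien-1-yl N,N-diisopropylcarbamate; 17 isopropenylmagnesium bromide; 18 ethyl glyoxylate
Product: 21 ethyl (2R,4Z,8S,9E,11E)-15-(furan-3-yl)-2-hydroxy-4,8,12-trimethylpentadeca-4,9,11-trienoate, via boronate complex 19 (not isolated), via allylboronate 20 (not isolated)
Conditions: 17 (1.0 equiv), THF/Et2O, −78 °C; −78 → 35 °C; then 18 (freshly distilled), 0 °C → rt; H2O
Reagents that add atoms: none
Why: Grignard 17 adds to the boron of 16 to give the tetracoordinate boronate 19; on warming, the isopropenyl group migrates from boron to C5 anti to the departing carbamate (1,2-metallate shift, inversion at carbon, Mg2+ assisting the leaving group), which forms C4–C5 and turns the (1S) centre of 16 into the (R)-configured allylboronate 20. The closest known reaction types are the Grignard-induced Matteson-type 1,2-shift of α-carbamoyloxy alkylboronates and the lithiation–borylation–allylation of carbamates with vinylboronates, which passes through the same kind of boronate complex. 20 then adds to aldehyde 18 through a closed six-membered Zimmerman–Traxler chair (type I allylboration; no ring is closed in the product) that forms C2–C3 and moves the alkene to C4=C5. Geometry: the C6 chain on the boron-bearing carbon takes the pseudo-axial position, because the pseudo-equatorial position is eclipsed with the C4 methyl group (A1,2 strain) and gauche to a pinacolato oxygen; an axial chain ends cis to C3, which is 4Z. C2: with the ester group of 18 equatorial, the aldehyde face is fixed by the allyl face that carries boron, so (R)-C5–B becomes (2R)-C–O by 1,3-chirality transfer. The minor equatorial pathway would give the (2S,4E) isomer, which is a geometric isomer and can be removed at the ester stage. The step needs carbon over oxygen migration in 19 (alkenyl groups migrate readily), no second addition of 17 to 20 (one equivalent, low temperature), and no attack on diene or furan (a vinyl Grignard neither adds to an unactivated diene nor metalates a furan at these temperatures, and the allylboration needs no Lewis acid). C8 is a spectator throughout.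

Step 10
Reactants: 21 ethyl (2R,4Z,8S,9E,11E)-15-(furan-3-yl)-2-hydroxy-4,8,12-trimethylpentadeca-4,9,11-trienoate
Product: 22 (2R,4Z,8S,9E,11E)-15-(furan-3-yl)-2-hydroxy-4,8,12-trimethylpentadeca-4,9,11-trienoic acid
Conditions: LiOH, THF/H2O, 0 °C → rt; then 1 M HCl to pH 4, 0 °C
Reagents that add atoms: lithium hydroxide, [Li+].[OH-]
Why: Saponification of an α-hydroxy ester is fast under mild conditions, so C2 should not epimerise and the skipped C4=C5 alkene should not migrate; the cold, weakly acidic work-up spares furan and diene.

## Compound list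

1 | (3S)-3,7-dimethylocta-1,6-diene [(S)-β-citronellene] | C=C[C@@H](C)CCC=C(C)C | starting material
2 | (4S)-4-methylhex-5-enal | C=C[C@@H](C)CCC=O | intermediate
3 | (4S)-4-methylhex-5-en-1-ol | C=C[C@@H](C)CCCO | intermediate
4 | (4S)-4-methylhex-5-en-1-yl N,N-diisopropylcarbamate | C=C[C@@H](C)CCCOC(=O)N(C(C)C)C(C)C | intermediate
5 | (1S,4S)-1-lithio-4-methylhex-5-en-1-yl N,N-diisopropylcarbamate (sparteine complex, ligand not drawn) | C=C[C@@H](C)CC[C@H]([Li])OC(=O)N(C(C)C)C(C)C | intermediate
6 | (1S,4S)-4-methyl-1-(4,4,5,5-tetramethyl-1,3,2-dioxaborolan-2-yl)hex-5-en-1-yl N,N-diisopropylcarbamate | C=C[C@@H](C)CC[C@H](B1OC(C)(C)C(C)(C)O1)OC(=O)N(C(C)C)C(C)C | intermediate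
7 | 4,4,5,5-tetramethyl-2-vinyl-1,3,2-dioxaborolane | C=CB1OC(C)(C)C(C)(C)O1 | starting material
8 | (1S,4S,5E)-4-methyl-1,6-bis(4,4,5,5-tetramethyl-1,3,2-dioxaborolan-2-yl)hex-5-en-1-yl N,N-diisopropylcarbamate | CC1(C)OB(/C=C/[C@@H](C)CC[C@H](B2OC(C)(C)C(C)(C)O2)OC(=O)N(C(C)C)C(C)C)OC1(C)C | intermediate
9 | 3-bromofuran | Brc1ccoc1 | starting material
10 | (5-iodopent-1-yn-1-yl)trimethylsilane | C[Si](C)(C)C#CCCCI | starting material
11 | [5-(trimethylsilyl)pent-4-yn-1-yl]zinc iodide | C[Si](C)(C)C#CCCC[Zn]I | intermediate
12 | [5-(furan-3-yl)pent-1-yn-1-yl]trimethylsilane | C[Si](C)(C)C#CCCCc1ccoc1 | intermediate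
13 | 3-(pent-4-yn-1-yl)furan | C#CCCCc1ccoc1 | intermediate
14 | [(1E)-5-(furan-3-yl)-2-methylpent-1-en-1-yl]dimethylalane | C[Al](C)/C=C(\C)CCCc1ccoc1 | intermediate
15 | 3-[(4E)-5-iodo-4-methylpent-4-en-1-yl]furan | I/C=C(\C)CCCc1ccoc1 | intermediate
16 | (1S,4S,5E,7E)-11-(furan-3-yl)-4,8-dimethyl-1-(4,4,5,5-tetramethyl-1,3,2-dioxaborolan-2-yl)undeca-5,7-dien-1-yl N,N-diisopropylcarbamate | CC(C)N(C(C)C)C(=O)O[C@H](CC[C@H](C)/C=C/C=C(\C)CCCc1ccoc1)B1OC(C)(C)C(C)(C)O1 | intermediate
17 | isopropenylmagnesium bromide (prop-1-en-2-ylmagnesium bromide) | CC(=C)[Mg]Br | starting material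
18 | ethyl glyoxylate (ethyl 2-oxoacetate) | CCOC(=O)C=O | starting material
19 | bromomagnesium isopropenyl boronate complex of 16 (boron tetracoordinate, C5 still S) | CC(C)N(C(C)C)C(=O)O[C@H](CC[C@H](C)/C=C/C=C(\C)CCCc1ccoc1)[B-]1(C(C)=C)OC(C)(C)C(C)(C)O1.[Mg+]Br | intermediate
20 | 2-[(3R,6S,7E,9E)-13-(furan-3-yl)-2,6,10-trimethyltrideca-1,7,9-trien-3-yl]-4,4,5,5-tetramethyl-1,3,2-dioxaborolane | C=C(C)[C@@H](CC[C@H](C)/C=C/C=C(\C)CCCc1ccoc1)B1OC(C)(C)C(C)(C)O1 | intermediate
21 | ethyl (2R,4Z,8S,9E,11E)-15-(furan-3-yl)-2-hydroxy-4,8,12-trimethylpentadeca-4,9,11-trienoate | C/C(=C/CC[C@H](C)/C=C/C=C(\C)CCCc1ccoc1)C[C@@H](O)C(=O)OCC | intermediate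
22 | (2R,4Z,8S,9E,11E)-15-(furan-3-yl)-2-hydroxy-4,8,12-trimethylpentadeca-4,9,11-trienoic acid | C/C(=C/CC[C@H](C)/C=C/C=C(\C)CCCc1ccoc1)C[C@@H](O)C(=O)O | target

## Step count and risk

Total steps: 10. Longest linear sequence: 7 (steps 1, 2, 3, 4, 8, 9, 10); steps 5–7 build the furan fragment 15.

**Step 9 (key step).** Most likely to go wrong:
- slow or incomplete 1,2-migration in the hindered complex 19, with oxygen migration or reversal of the Grignard addition;
- a second addition of 17 to 20, which would change the boron ligand set and erode Z selectivity;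
- leakage through the equatorial transition state.

Any C5 epimer carried from step 3 ends as the inseparable C2 epimer. Fallback, from 16 back to 21 by stepwise classical chemistry: perborate oxidation of the C–B bond of 16 gives a hemiacetal carbamate that collapses to (4S,5E,7E)-11-(furan-3-yl)-4,8-dimethylundeca-5,7-dienal F1. Stork–Zhao olefination with the ylide from (1-iodoethyl)triphenylphosphonium iodide gives 3-[(4E,6E,8S,11Z)-12-iodo-4,8-dimethyltrideca-4,6,11-trien-1-yl]furan F2. Iodine–magnesium exchange (i-PrMgCl·LiCl) and copper-catalysed opening of ethyl (2R)-oxirane-2-carboxylate at its CH2 carbon then returns to 21.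

**Step 8.** Most likely to go wrong: hydroxide-induced degradation of the α-carbamoyloxy boronate under the basic aqueous coupling conditions (hydroxy-ate formation followed by displacement of the carbamate, or protodeboronation), because that boron is also Lewis acidic. Fallback, from 15 and 6 to 16 without any base and without passing through 8: Negishi coupling of 15 with vinylzinc bromide gives 3-[(4E)-4-methylhepta-4,6-dien-1-yl]furan F3, and cross-metathesis of its terminal vinyl group with 6 gives 16 directly. Geometry control at C9=C10 would be weaker in this variant.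

**Step 3.** Most likely to go wrong: incomplete enantioselection in the deprotonation, or a 1,2-shift of an alkoxy ligand in the borate before the quench. Both matter because the C5 epimer cannot be removed later. Fallback with another source of chirality, from aldehyde 2 (isolated after a dimethyl sulfide work-up of step 1) back to 6: copper(I)/chiral bisphosphine-catalysed enantioselective addition of bis(pinacolato)diboron to the C=O group gives (1S,4S)-4-methyl-1-(4,4,5,5-tetramethyl-1,3,2-dioxaborolan-2-yl)hex-5-en-1-ol F4 (ligand enantiomer chosen for the 1S product), which is carbamoylated in situ to 6.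

**Step 4.** Most likely to go wrong: sluggish metathesis at the α-branched vinyl group, with alkene migration by ruthenium hydride species that would scramble C8. Fallback without metathesis, from 6 back to 8: ozonolysis of the vinyl group gives (1S,4S)-4-methyl-5-oxo-1-(4,4,5,5-tetramethyl-1,3,2-dioxaborolan-2-yl)pentyl N,N-diisopropylcarbamate F5, and Takai–Utimoto boryl-olefination (Cl2CHBpin, CrCl2, LiI) returns to 8 as the (E)-alkenylboronate.

**Step 1.** Most likely to go wrong: over-oxidation, i.e. partial cleavage of the vinyl group once the trisubstituted alkene is consumed. Fallback, from 1 back to 3: peracid epoxidation (only the trisubstituted alkene reacts) gives 2,2-dimethyl-3-[(3S)-3-methylpent-4-en-1-yl]oxirane F6, periodic acid cleavage gives 2, and borohydride reduction gives 3.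

## Further compounds

F1 | step 9 | (4S,5E,7E)-11-(furan-3-yl)-4,8-dimethylundeca-5,7-dienal | O=CCC[C@H](C)/C=C/C=C(\C)CCCc1ccoc1
F2 | step 9 | 3-[(4E,6E,8S,11Z)-12-iodo-4,8-dimethyltrideca-4,6,11-trien-1-yl]furan | C/C(I)=C/CC[C@H](C)/C=C/C=C(\C)CCCc1ccoc1
F3 | step 8 | 3-[(4E)-4-methylhepta-4,6-dien-1-yl]furan | C=C/C=C(\C)CCCc1ccoc1
F4 | step 3 | (1S,4S)-4-methyl-1-(4,4,5,5-tetramethyl-1,3,2-dioxaborolan-2-yl)hex-5-en-1-ol | C=C[C@@H](C)CC[C@H](B1OC(C)(C)C(C)(C)O1)O
F5 | step 4 | (1S,4S)-4-methyl-5-oxo-1-(4,4,5,5-tetramethyl-1,3,2-dioxaborolan-2-yl)pentyl N,N-diisopropylcarbamate | O=C[C@@H](C)CC[C@H](B1OC(C)(C)C(C)(C)O1)OC(=O)N(C(C)C)C(C)C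
F6 | step 1 | 2,2-dimethyl-3-[(3S)-3-methylpent-4-en-1-yl]oxirane (both epimers at the ring CH) | CC1(C)OC1CC[C@H](C)C=C
A1 | alternative 1 | 3-[(4E,6E,8S,11Z)-13-bromo-4,8,12-trimethyltrideca-4,6,11-trien-1-yl]furan | BrC/C(C)=C\CC[C@H](C)/C=C/C=C(\C)CCCc1ccoc1
A2 | alternative 1 | 4-benzyl-3-{[(4-methoxybenzyl)oxy]acetyl}-1,3-oxazolidin-2-one (one enantiomer; auxiliary stereocentre left unspecified in the SMILES) | COc1ccc(COCC(=O)N2C(=O)OCC2Cc2ccccc2)cc1
A3 | alternative 2 | (3R,6S,7E,9E)-13-(furan-3-yl)-2,6,10-trimethyltrideca-1,7,9-trien-3-ol | C=C(C)[C@H](O)CC[C@H](C)/C=C/C=C(\C)CCCc1ccoc1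
A4 | alternative 2 | propan-2-yl {[(3R,6S,7E,9E)-13-(furan-3-yl)-2,6,10-trimethyltrideca-1,7,9-trien-3-yl]oxy}acetate | C=C(C)[C@H](OCC(=O)OC(C)C)CC[C@H](C)/C=C/C=C(\C)CCCc1ccoc1
A5 | alternative 3 | 3-[(4E,6E)-8-chloro-4-methylnona-4,6-dien-1-yl]furan (racemate) | CC(Cl)/C=C/C=C(\C)CCCc1ccoc1
A6 | alternative 3 | {(3Z,6R)-6-[(tert-butyldimethylsilyl)oxy]-7-ethoxy-4-methyl-7-oxohept-3-en-1-yl}zinc iodide | C/C(=C/CC[Zn]I)C[C@@H](O[Si](C)(C)C(C)(C)C)C(=O)OCC
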